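As the chemist choosing between Saturday's and Friday's flask, I had three earlier runs to read.

common to all: substrate 0.40 M

|  | first nucleophile | solid second nucleophile | temperature | remark | time |
|---|---|---|---|---|---|
| west | 1.4 equiv | 4 equiv | 0 °C | run made earlier |  |
| north | 2.2 equiv | 4 equiv | 12 °C | run made earlier |  |
| east | 1 equiv | 2 equiv | 0 °C | run made earlier |  |
| Saturday's | 1.00 equiv | 4.00 equiv | 5 °C |  | 12 h |
| Friday's | 1.00 equiv | 4.00 equiv | 20 °C |  | 12 h |

| run | time / h | target / % |
|---|---|---|
| west | 1.00 | 3.0 |
| west | 2.00 | 7.6 |
| west | 3.00 | 10.4 |
| west | 6.00 | 18.8 |
| west | 12.0 | 32.2 |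
| north | 1.00 | 11.8 |
| north | 2.00 | 19.9 |
| north | 3.00 | 28.1 |
| north | 6.00 | 44.6 |
| north | 12.0 | 62.0 |
| east | 1.00 | 2.9 |
| east | 2.00 | 6.1 |
| east | 3.00 | 7.0 |
| east | 6.00 | 13.9 |
| east | 12.0 | 24.3 |

(each reading ± 0.5 percentage points)

- amounts and yields of target count idle adduct too
- given per volume of solution although it is solid: solid second nucleophile
- on the list of suspects stand: solid second nucleophile <-> second nucleophile; second nucleophile + target <-> idle adduct; substrate <-> dormant form; substrate <-> intermediate; second nucleophile + intermediate -> other capture product; first nucleophile + intermediate -> target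
- at the start none of the solid second nucleophile is in solution

1. the flask with the highest amount of target, in percent of the substrate charged ("all alike" if they lie within 1.5 percentage points) (Saturday's / Friday's / all alike)
2. final target, as a percentage of the substrate charged, in Saturday's
3. final target, as a percentage of the substrate charged, in Friday's

I read the table through one number, the pairing time. This was the inverse of an apparent second-order constant times the substrate charge: the hours at which, with equal charges of substrate and first nucleophile, target equals the substrate not yet turned to target.

East has equal charges, so its last reading gave 37.4 h. West, with 1.4 equiv of first nucleophile and 4 equiv of solid against east's 2 equiv, gave 37.7 h. So the two pairing times, each read from one last reading, stood close, and I saw no effect of the solid in them.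

North, at 12 °C, gave 18.6 h from its reading at 3.00 h. Its reading at 12.0 h gave 22.6 h, which is longer. So north's pairing time, as read, stretched by a factor of 1.21.

I took the logarithm of the pairing time, from east's last reading and north's reading at 3.00 h, as straight in temperature. That gave 28.0 h at 5 °C, and this pairing time at 5 °C is what I carried forward. Saturday's temperature lay nearer east's than north's, so I left its pairing time unstretched and reckoned 30.0 %. For Friday's I reckoned 11.7 h, stretched it by north's factor, and got 45.8 %. So I expected Friday's to be higher.

The forecast named Friday's, with 29 % for Saturday's and 35 % for Friday's, saying “Friday is probably still higher”, and its Friday's figure is lower than mine.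

The flasks gave Friday's as the higher one, with 29.6 % in Saturday's and 45.7 % in Friday's.

    solid second nucleophile ⇌ second nucleophile, rate k1*(cs1 - [second nucleophile]) while solid is left; crystals form when [second nucleophile] > cs1 (solubility = 0.130 M, k = 0.320 /h)
    second nucleophile + target ⇌ idle adduct, settled at all times (K = 0.970 /M, ΔH = −32.0 kJ/mol)
    substrate ⇌ dormant form (K = 0.360, k = 0.0370 /h, Ea = 99.0 kJ/mol, ΔH = 17.0 kJ/mol)
    substrate ⇌ intermediate (K = 0.00690, k = 0.740 /h, Ea = 76.0 kJ/mol, ΔH = −10.0 kJ/mol)
    second nucleophile + intermediate → other capture product (k = 4.00 /M/h, Ea = 74.0 kJ/mol)
    first nucleophile + intermediate → target (k = 16.0 /M/h, Ea = 52.0 kJ/mol)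
    (constants at 5 °C)

The neighbouring flask is Saturday's with 1.70 equiv of first nucleophile. I kept the pairing time of 28.0 h and used the same rate law for unequal charges, which gave 46.0 %. That flask gave 44.1 %, more than Saturday's 29.6 %, and 40 % of the substrate charged stood unbound at the end.

The runs are calculated with constants of no real substance; scatter was added.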